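**Plan**
- Numbering: spiroketal O1, C2 (hexyl chain), C3, C4, C5 (spiro), O6, C7 (methyl), C8, C9; ring A = O1–C5, ring B = C5–C9.
- Cuts, in retrosynthetic order: the phthalide C(=O)–aryl and C(=O)–O bonds (CO insertion), the aryl ketone C–C bond (acylation), the spiroketal O1–C5 bond, then C5–C9 of ring B, the ester C–O bond, and the chain C–C bond next to C2 (cuprate on a glutamate-derived lactone).
- Enabling feature: C5 is a carboxyl-level carbon that already bears O6, and O6–C7–C8–C9 is a homoallylic alcohol in disguise. Ring B is therefore the cyclic enol ether of an ester of (R)-pent-4-en-2-ol: C5–C9 is made as the C=C of a 4,5-dihydrofuran by ring-closing ester carbonyl–olefin metathesis, and that enol ether is the latent oxocarbenium ion for ring A.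
- Forward order: lactone → silyloxy acid → pentenyl ester → ring B (key) → ring A and spiro centre → aryl ketone → carbinol → phthalide ring last.
- Stereochemistry: C2 from (S)-5-(tosyloxymethyl)butyrolactone (L-glutamic acid pool); C7 from (R)-pent-4-en-2-ol; C5 by thermodynamic spiroketalization with separation and recycling; phthalide C3 by CBS reduction.

Key step: step 4

Remark: the spiro centre of a 1,6-dioxaspiro[4.4]nonane equilibrates under acid, so it is set under thermodynamic control in step 5 and only non-acidic conditions are used afterwards.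

Step 1
Reactants: 1 1-bromo-5-chloropentane; 2 (S)-(5-oxooxolan-2-yl)methyl 4-methylbenzenesulfonate
Product: 5 (5R)-5-(6-chlorohexyl)oxolan-2-one, via (5-chloropentyl)magnesium bromide 3 (not isolated), via bromomagnesium bis(5-chloropentyl)cuprate 4 (not isolated)
Conditions: Mg, THF, rt; CuBr·SMe2 (0.5 equiv. per Grignard), THF, −40 °C; then 2, −40 → 0 °C; NH4Cl (aq.)
Reagents that add atoms: none
Why: Organocuprate substitution of a primary tosylate (SN2 at CH2), in which the cuprate should leave the lactone carbonyl and the primary chloride alone at low temperature; the stereocentre is not touched and its descriptor changes from S to R only through the priority change.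

Step 2
Reactants: 5 (5R)-5-(6-chlorohexyl)oxolan-2-one
Product: 8 (4R)-4-[(tert-butyldimethylsilyl)oxy]-10-chlorodecanoic acid, via potassium (4R)-10-chloro-4-hydroxydecanoate 6 (not isolated), via silyl ester silyl ether 7 (not isolated)
Conditions: KOH, MeOH/H2O, rt; evaporate; TBSCl, imidazole, DMF, rt; K2CO3, MeOH/THF/H2O, rt; 1 M HCl to pH 4, 0 °C
Reagents that add atoms: potassium hydroxide ([K+].[OH-]); tert-butyldimethylsilyl chloride (CC(C)(C)[Si](C)(C)Cl)
Why: Lactone saponification, exhaustive silylation and selective cleavage of the labile silyl ester (the standard lactone to silyloxy acid sequence) should give the acid with the C4 oxygen blocked against relactonization and the carbinol configuration unchanged.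

Step 3
Reactants: 8 (4R)-4-[(tert-butyldimethylsilyl)oxy]-10-chlorodecanoic acid; 9 (R)-pent-4-en-2-ol
Product: 10 (2R)-pent-4-en-2-yl (4R)-4-[(tert-butyldimethylsilyl)oxy]-10-chlorodecanoate
Conditions: DCC, DMAP (cat.), CH2Cl2, 0 °C → rt
Reagents that add atoms: none
Why: Steglich esterification acylates the alcohol oxygen, so both stereocentres are retained and the ester that maps onto C5, O6, C7, C8 and C9 of ring B is in place.

Step 4
Reactants: 10 (2R)-pent-4-en-2-yl (4R)-4-[(tert-butyldimethylsilyl)oxy]-10-chlorodecanoate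
Product: 11 tert-butyl({(3R)-9-chloro-1-[(5R)-5-methyl-4,5-dihydrofuran-2-yl]nonan-3-yl}oxy)dimethylsilane
Conditions: TiCl4, TMEDA, Zn, PbCl2 (cat.), CH3CHBr2, THF/CH2Cl2, 0 → 65 °C; K2CO3 (aq.); basic alumina
Reagents that add atoms: none
Why: Carbonyl–olefin metathesis in the form of the Takai–Utimoto olefinic-ester cyclization: the titanium ethylidene made from CH3CHBr2, Zn and TiCl4 first exchanges with the terminal alkene through a titanacyclobutane (propene lost), and the tethered titanium alkylidene at C9 then adds across the ester C5=O to an oxatitanacyclobutane that collapses to the C5=C9 double bond and a titanium oxo species. The closest known reaction type is the conversion of olefinic esters into cyclic enol ethers with reduced titanium alkylidenes (and its two-stage methylenation/metathesis counterpart) used for polyether rings. Ring B is closed as a 4,5-dihydrofuran by ring-closing carbonyl olefination, a [2+2]/retro-[2+2] sequence that joins C9 and C5 inside a five-membered ring, so no disfavoured cyclization mode is involved. No stereocentre is created: C7 and the silyloxy carbinol are spectators, and the new sp2 carbon C5 becomes the spiro stereocentre only in step 5. The step needs alkene exchange to outrun direct ethylidenation of the carbonyl and needs this carbonyl to be the only one attacked; the unhindered vinyl group, the short tether that makes carbonyl capture intramolecular, the slow-reacting secondary-alkyl ester and the absence of any other C=O or alkene (the aryl ketone and the lactone are introduced later) should secure this, while the TBS ether and the primary chloride are inert to the reagent.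

Step 5
Reactants: 11 tert-butyl({(3R)-9-chloro-1-[(5R)-5-methyl-4,5-dihydrofuran-2-yl]nonan-3-yl}oxy)dimethylsilane
Product: 12 (2R,5S,7R)-2-(6-chlorohexyl)-7-methyl-1,6-dioxaspiro[4.4]nonane
Conditions: 48% aq. HF, MeCN, 0 °C → rt; NaHCO3 (aq.); chromatography
Reagents that add atoms: none
Why: Acid-catalysed spiroketalization (hydroalkoxylation of an enol ether): desilylation frees the C2 hydroxyl, protonation at C9 gives the ring-B oxocarbenium ion and the hydroxyl closes ring A; the spiro centre is set under thermodynamic control, where the (5S) epimer, with each ring oxygen pseudo-axial on the other ring and both alkyl groups pseudo-equatorial, should be favoured, and it is separated from the (5R) epimer, which is re-equilibrated under the same acid.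

Step 6
Reactants: 13 3,5-dimethoxybenzoic acid
Product: 14 2-bromo-3,5-dimethoxybenzoic acid
Conditions: NBS (1.0 equiv.), MeCN, 0 °C → rt
Reagents that add atoms: N-bromosuccinimide (O=C1CCC(=O)N1Br)
Why: Electrophilic aromatic bromination should go to C2, which is para to one methoxy group and ortho to the other and less hindered than the position between the two methoxy groups.

Step 7
Reactants: 14 2-bromo-3,5-dimethoxybenzoic acid
Product: 15 2-bromo-3,5-dimethoxybenzoyl chloride
Conditions: (COCl)2, DMF (cat.), CH2Cl2, 0 °C → rt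
Reagents that add atoms: oxalyl chloride (O=C(Cl)C(=O)Cl)
Why: Acid chloride formation through the chloroiminium species from oxalyl chloride and DMF is routine for benzoic acids and leaves the aryl bromide untouched.

Step 8
Reactants: 12 (2R,5S,7R)-2-(6-chlorohexyl)-7-methyl-1,6-dioxaspiro[4.4]nonane; 15 2-bromo-3,5-dimethoxybenzoyl chloride
Product: 17 1-(2-bromo-3,5-dimethoxyphenyl)-7-[(2R,5S,7R)-7-methyl-1,6-dioxaspiro[4.4]nonan-2-yl]heptan-1-one, via spiroketal hexylmagnesium chloride 16 (not isolated)
Conditions: Mg, I2 (cat.), THF, reflux; then 15, CuI (5 mol%), THF, −78 → −20 °C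
Reagents that add atoms: none
Why: Grignard formation from the primary chloride and copper-catalysed acylation by the acid chloride (ketone synthesis) should stop at the hindered ortho-bromoaryl ketone, since at low temperature the acid chloride reacts far faster than the product or the aryl bromide, and the basic medium leaves the spiroketal unchanged.

Step 9
Reactants: 17 1-(2-bromo-3,5-dimethoxyphenyl)-7-[(2R,5S,7R)-7-methyl-1,6-dioxaspiro[4.4]nonan-2-yl]heptan-1-one
Product: 18 (1R)-1-(2-bromo-3,5-dimethoxyphenyl)-7-[(2R,5S,7R)-7-methyl-1,6-dioxaspiro[4.4]nonan-2-yl]heptan-1-ol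
Conditions: (S)-2-methyl-CBS-oxazaborolidine (10 mol%), BH3·SMe2, THF, −20 °C; MeOH
Reagents that add atoms: none
Why: Corey–Bakshi–Shibata reduction: the (S)-oxazaborolidine–borane complex binds the ketone with the large ortho-bromoaryl group away from the catalyst and delivers hydride to the face that gives the (R)-carbinol, as with aryl alkyl ketones in general.

Step 10
Reactants: 18 (1R)-1-(2-bromo-3,5-dimethoxyphenyl)-7-[(2R,5S,7R)-7-methyl-1,6-dioxaspiro[4.4]nonan-2-yl]heptan-1-ol
Product: 19 (3R)-5,7-dimethoxy-3-{6-[(2R,5S,7R)-7-methyl-1,6-dioxaspiro[4.4]nonan-2-yl]hexyl}-2-benzofuran-1(3H)-one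
Conditions: Pd(OAc)2 (5 mol%), Xantphos (10 mol%), CO (1 atm), K2CO3, toluene, 100 °C
Reagents that add atoms: carbon monoxide ([C-]#[O+])
Why: Palladium-catalysed carbonylative lactonization (intramolecular alkoxycarbonylation of an aryl bromide): oxidative addition of zerovalent palladium into the C–Br bond, CO insertion and capture of the acylpalladium by the neighbouring benzylic alkoxide should close the phthalide under basic conditions that touch neither the carbinol stereocentre nor the spiroketal.

**Compound list**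
1 | 1-bromo-5-chloropentane | ClCCCCCBr | starting material
2 | (S)-(5-oxooxolan-2-yl)methyl 4-methylbenzenesulfonate | Cc1ccc(cc1)S(=O)(=O)OC[C@@H]1CCC(=O)O1 | starting material
3 | (5-chloropentyl)magnesium bromide | ClCCCCC[Mg]Br | intermediate
4 | bromomagnesium bis(5-chloropentyl)cuprate | ClCCCCC[Cu-]CCCCCCl.[Mg+]Br | intermediate
5 | (5R)-5-(6-chlorohexyl)oxolan-2-one | ClCCCCCC[C@@H]1CCC(=O)O1 | intermediate
6 | potassium (4R)-10-chloro-4-hydroxydecanoate | [K+].[O-]C(=O)CC[C@H](O)CCCCCCCl | intermediate
7 | tert-butyldimethylsilyl (4R)-4-[(tert-butyldimethylsilyl)oxy]-10-chlorodecanoate | CC(C)(C)[Si](C)(C)OC(=O)CC[C@H](O[Si](C)(C)C(C)(C)C)CCCCCCCl | intermediate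
8 | (4R)-4-[(tert-butyldimethylsilyl)oxy]-10-chlorodecanoic acid | OC(=O)CC[C@H](O[Si](C)(C)C(C)(C)C)CCCCCCCl | intermediate
9 | (R)-pent-4-en-2-ol | C[C@@H](O)CC=C | starting material
10 | (2R)-pent-4-en-2-yl (4R)-4-[(tert-butyldimethylsilyl)oxy]-10-chlorodecanoate | C=CC[C@@H](C)OC(=O)CC[C@H](O[Si](C)(C)C(C)(C)C)CCCCCCCl | intermediate
11 | tert-butyl({(3R)-9-chloro-1-[(5R)-5-methyl-4,5-dihydrofuran-2-yl]nonan-3-yl}oxy)dimethylsilane | C[C@@H]1CC=C(CC[C@H](O[Si](C)(C)C(C)(C)C)CCCCCCCl)O1 | intermediate
12 | (2R,5S,7R)-2-(6-chlorohexyl)-7-methyl-1,6-dioxaspiro[4.4]nonane | ClCCCCCC[C@@H]1CC[C@]2(CC[C@@H](C)O2)O1 | intermediate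
13 | 3,5-dimethoxybenzoic acid | COc1cc(OC)cc(c1)C(=O)O | starting material
14 | 2-bromo-3,5-dimethoxybenzoic acid | COc1cc(OC)c(Br)c(c1)C(=O)O | intermediate
15 | 2-bromo-3,5-dimethoxybenzoyl chloride | COc1cc(OC)c(Br)c(c1)C(=O)Cl | intermediate
16 | chlorido{6-[(2R,5S,7R)-7-methyl-1,6-dioxaspiro[4.4]nonan-2-yl]hexyl}magnesium | Cl[Mg]CCCCCC[C@@H]1CC[C@]2(CC[C@@H](C)O2)O1 | intermediate
17 | 1-(2-bromo-3,5-dimethoxyphenyl)-7-[(2R,5S,7R)-7-methyl-1,6-dioxaspiro[4.4]nonan-2-yl]heptan-1-one | COc1cc(OC)c(Br)c(c1)C(=O)CCCCCC[C@@H]1CC[C@]2(CC[C@@H](C)O2)O1 | intermediate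
18 | (1R)-1-(2-bromo-3,5-dimethoxyphenyl)-7-[(2R,5S,7R)-7-methyl-1,6-dioxaspiro[4.4]nonan-2-yl]heptan-1-ol | COc1cc(OC)c(Br)c(c1)[C@H](O)CCCCCC[C@@H]1CC[C@]2(CC[C@@H](C)O2)O1 | intermediate
19 | (3R)-5,7-dimethoxy-3-{6-[(2R,5S,7R)-7-methyl-1,6-dioxaspiro[4.4]nonan-2-yl]hexyl}-2-benzofuran-1(3H)-one | COc1cc(OC)c2c(c1)[C@@H](CCCCCC[C@@H]1CC[C@]3(CC[C@@H](C)O3)O1)OC2=O | target

**Step count:** 10 steps in total. The longest linear sequence is 8 steps (steps 1–5 and 8–10); steps 6 and 7 form a two-step side branch that joins at step 8.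

**Steps most likely to fail**

Step 4. Direct ethylidenation of the ester carbonyl may outrun the alkene exchange, so that an acyclic enol ether accumulates instead of the ring. The fallback separates the two events. From ester 10, methylenation with Cp2TiMe2 (toluene, 65 °C) should give the diene tert-butyl{[(5R)-11-chloro-2-{[(2R)-pent-4-en-2-yl]oxy}undec-1-en-5-yl]oxy}dimethylsilane F1. Enol ether–olefin ring-closing metathesis of this diene with the second-generation Grubbs catalyst RuCl2(=CHPh)(H2IMes)(PCy3) (toluene, 70 °C, ethene lost) then forms the same C5=C9 bond and rejoins the route at 11.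

Step 5. The ring closure is reversible and may discriminate poorly between the two spiro epimers, which as non-polar oils may also fail to separate. The fallback moves the resolution to the end. The unseparated mixture from 11, containing 12 and its epimer (2R,5R,7R)-2-(6-chlorohexyl)-7-methyl-1,6-dioxaspiro[4.4]nonane F2, is taken through the chemistry of steps 8 to 10. This passes through the Grignard reagent chlorido{6-[(2R,5R,7R)-7-methyl-1,6-dioxaspiro[4.4]nonan-2-yl]hexyl}magnesium F3, the ketone 1-(2-bromo-3,5-dimethoxyphenyl)-7-[(2R,5R,7R)-7-methyl-1,6-dioxaspiro[4.4]nonan-2-yl]heptan-1-one F4, the carbinol (1R)-1-(2-bromo-3,5-dimethoxyphenyl)-7-[(2R,5R,7R)-7-methyl-1,6-dioxaspiro[4.4]nonan-2-yl]heptan-1-ol F5 and the phthalide (3R)-5,7-dimethoxy-3-{6-[(2R,5R,7R)-7-methyl-1,6-dioxaspiro[4.4]nonan-2-yl]hexyl}-2-benzofuran-1(3H)-one F6. The polar, UV-active phthalides are then separated by preparative HPLC, and F6 is equilibrated with PPTS in CH2Cl2 and separated again, so that the route is rejoined at 19.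

Step 10. Oxidative addition into the electron-rich C–Br bond, flanked by a methoxy group and the carbinol side chain, may be slow, so that protodebromination or oxidation of the benzylic alcohol takes over. The fallback is an anionic carboxylation. From 18, n-BuLi (2.2 equiv., THF, −78 °C; alkoxide formation, then bromine–lithium exchange) followed by CO2 should give, after careful acidification to pH 5 (NaH2PO4), the hydroxy acid 2-{(1R)-1-hydroxy-7-[(2R,5S,7R)-7-methyl-1,6-dioxaspiro[4.4]nonan-2-yl]heptyl}-4,6-dimethoxybenzoic acid F7. This acid should lactonize spontaneously with loss of water and rejoin the route at 19.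

**Further compounds**
F1 | step 4 | tert-butyl{[(5R)-11-chloro-2-{[(2R)-pent-4-en-2-yl]oxy}undec-1-en-5-yl]oxy}dimethylsilane | C=CC[C@@H](C)OC(=C)CC[C@H](O[Si](C)(C)C(C)(C)C)CCCCCCCl
F2 | step 5 | (2R,5R,7R)-2-(6-chlorohexyl)-7-methyl-1,6-dioxaspiro[4.4]nonane | ClCCCCCC[C@@H]1CC[C@@]2(CC[C@@H](C)O2)O1
F3 | step 5 | chlorido{6-[(2R,5R,7R)-7-methyl-1,6-dioxaspiro[4.4]nonan-2-yl]hexyl}magnesium | Cl[Mg]CCCCCC[C@@H]1CC[C@@]2(CC[C@@H](C)O2)O1
F4 | step 5 | 1-(2-bromo-3,5-dimethoxyphenyl)-7-[(2R,5R,7R)-7-methyl-1,6-dioxaspiro[4.4]nonan-2-yl]heptan-1-one | COc1cc(OC)c(Br)c(c1)C(=O)CCCCCC[C@@H]1CC[C@@]2(CC[C@@H](C)O2)O1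
F5 | step 5 | (1R)-1-(2-bromo-3,5-dimethoxyphenyl)-7-[(2R,5R,7R)-7-methyl-1,6-dioxaspiro[4.4]nonan-2-yl]heptan-1-ol | COc1cc(OC)c(Br)c(c1)[C@H](O)CCCCCC[C@@H]1CC[C@@]2(CC[C@@H](C)O2)O1
F6 | step 5 | (3R)-5,7-dimethoxy-3-{6-[(2R,5R,7R)-7-methyl-1,6-dioxaspiro[4.4]nonan-2-yl]hexyl}-2-benzofuran-1(3H)-one | COc1cc(OC)c2c(c1)[C@@H](CCCCCC[C@@H]1CC[C@@]3(CC[C@@H](C)O3)O1)OC2=O
F7 | step 10 | 2-{(1R)-1-hydroxy-7-[(2R,5S,7R)-7-methyl-1,6-dioxaspiro[4.4]nonan-2-yl]heptyl}-4,6-dimethoxybenzoic acid | COc1cc(OC)c(C(=O)O)c(c1)[C@H](O)CCCCCC[C@@H]1CC[C@]2(CC[C@@H](C)O2)O1
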